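The pitfall in a curve that bends is to blame the target for holding the catalyst back. I work with the fraction not yet turned to target and take minus its logarithm, which I call the reach. In a pseudo-first-order step under steady catalyst, the reach grows in proportion to time and to catalyst concentration.

| flask | substrate | free catalyst | remark | time |
|---|---|---|---|---|
| alder | 0.16 M | 17 mol% | run made earlier |  |
| cedar | 1.1 M | 17 mol% | run made earlier |  |
| green | 1.2 M | 17 mol% |  | 3.0 min |
| teal | 0.50 M | 17 mol% |  | 3.0 min |
| amber | 0.30 M | 17 mol% |  | 3.0 min |
| ochre | 1.0 M | 17 mol% |  | 3.0 min |
| blue | 0.20 M | 17 mol% |  | 3.0 min |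

| run | time / s | target / % | substrate / % |
|---|---|---|---|
| alder | 12.0 | 3.6 | 96.5 |
| alder | 30.0 | 6.8 | 92.6 |
| alder | 60.0 | 11.6 | 87.6 |
| alder | 90.0 | 14.7 | 84.2 |
| alder | 120 | 18.0 | 81.3 |
| cedar | 25.0 | 32.8 | 65.3 |
| cedar | 50.0 | 50.8 | 47.1 |
| cedar | 80.0 | 64.6 | 34.4 |
| cedar | 90.0 | 67.7 | 31.6 |
| cedar | 120 | 73.6 | 26.1 |

(scatter of a reading: 0.5 percentage points)

- the flasks by amount of target, in percent of the substrate charged, highest first, at 3.0 min (green / teal / amber / ochre / blue)
- the same order at 10 s (green / teal / amber / ochre / blue)
- the amount of target, in percent of the substrate charged of the flask you put first, at 3.0 min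
- the amount of target, in percent of the substrate charged of the flask you put last, at 3.0 min

- in a conversion other conformer counts as not yet reacted
- a reading or a percentage of target counts all its forms, free or not

At 120 s alder has a reach of 0.198 and cedar 1.33. Divided by the catalyst concentration charged, these are 7.30 M⁻¹ and 7.12 M⁻¹, close together, although cedar then holds 28.1 times alder's target concentration. But the reach does not keep step with time: alder has 0.123 at 60.0 s, so its second interval yields 0.610 of its first. I read this, with the scatter it carries, as catalyst fading by a fixed share per interval. Extending that series gives the quantity I carry, the reach per unit of catalyst concentration at 3.0 min: 8.77 M⁻¹.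

Now the ladder, fastest first. Read from alder, the catalyst's half-life is 84.0 s. Fresh catalyst in green would halve the fraction left in 36.3 s. That is shorter than the fading. In blue the same halving takes 218 s, longer than the fading, so in my reckoning blue's catalyst fades first. On the last rung I put any side loss: alder's two readings at 120 s leave a gap of 0.7 percentage points, about the scatter of 0.5 points, so I book none.

In my reckoning, at equal loading and equal time the reach rises with the charge, so I rank by charge at both times, green highest and blue lowest. My reckoning gives 83.3% for green and 25.8% for blue.

The forecast gives green > ochre > teal > amber > blue at 3.0 min and green > ochre > teal > amber > blue at 10 s, with 83% and 26%, holding that “The fall tracks time, not target concentration or conversion”.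

The flasks give green > ochre > teal > amber > blue at 3.0 min and green > ochre > teal > amber > blue at 10 s, with 83.4% in green and 26.1% in blue.

    crystals ⇌ target, rate k1*(cs1 - [target]) while solid is left; crystals form when [target] > cs1 (solubility = 0.140 M, k = 0.0840 s⁻¹)
    free catalyst → spent catalyst (k = 0.00830 s⁻¹)
    substrate ⇌ other conformer (K = 0.0100, k = 5.10 × 10⁻⁴ s⁻¹)
    free catalyst + other conformer → free catalyst + isomer of the product (k = 0.0750 M⁻¹ s⁻¹)
    substrate + free catalyst → free catalyst + target (k = 0.0960 M⁻¹ s⁻¹)

Green's 83.4% is a reach of 8.81 M⁻¹ per unit of catalyst, beside my 8.77 M⁻¹. At 3.00 min in green, substrate's half-life by the catalysed step is 2.6 min against 1.4 min for free catalyst, whereas with charges held it was 0.59 min. Green's crystals, 70.8% of the charge at 3.00 min, count as target, and the ceiling on dissolved target moves its amount by nothing.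

Take the flask like green but with 4.2 mol% of free catalyst: the carried reach leaves 64.3% unturned, so 35.7% target. The computed flask gives 36.1% target, with 63.0% substrate.

The earlier runs and the new flask were computed on assumed constants; noise was put on by code.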